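**Retrosynthetic overview**
1. 14 ⇐ 13: 13 carries C4–Br in place of C4–CHO, and the formyl group is set last by reductive carbonylation.
2. 13 ⇐ 7 + guaiazulene 8: the five-membered enone ring (C1, C2, C3, C3a, C7a) is drawn one atom larger, as the six-membered ring of an isothiochroman-4-one with sulfur bridging C2 and C3. One flask joins C2 to C3 of guaiazulene, closes C2–C3 and expels the sulfur.
3. Enabling feature: the fully substituted C2=C3 bond of the indenone ring lies between the C1 carbonyl and the benzo carbon C3a, and C2 carries the electron-rich five-membered ring of the azulene. With sulfur between them, C2 becomes a doubly activated (S, C=O) cation precursor for the azulene, and C3–H becomes benzylic and adjacent to cationic sulfur, hence acidic.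
4. 7 ⇐ 6 ⇐ 4 ⇐ 2 + 3 ⇐ 1: gem-dichlorination, Friedel–Crafts closure at the only free ortho C–H (fixes the Me/C=O/C/Br pattern), thioether formation, Grignard addition.
5. Ring order: benzene and azulene rings are bought, the six-membered sulfur ring is closed in step 3, and the five-membered ring arises from it by contraction in step 5.

Key step: step 5

Remark: the target has no stereocentre. The sp3 centres of the intermediates are carried as racemates or mixtures and are erased in step 5.

Step 1
Reactants: 1 2-bromo-5-methylbenzaldehyde
Product: 2 1-(2-bromo-5-methylphenyl)ethan-1-ol (racemic)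
Conditions: MeMgBr (1.2 equiv), THF, 0 °C; then 1 M HCl
Reagents that add atoms: methylmagnesium bromide, C[Mg]Br
Why: Grignard 1,2-addition to an aryl aldehyde, in which the carbinol centre forms as a racemate without consequence because this carbon becomes sp2 in step 5.

Step 2
Reactants: 2 1-(2-bromo-5-methylphenyl)ethan-1-ol; 3 sulfanylacetic acid (thioglycolic acid)
Product: 4 {[1-(2-bromo-5-methylphenyl)ethyl]sulfanyl}acetic acid (racemic)
Conditions: CF3CO2H/CH2Cl2, rt to 40 °C
Reagents that add atoms: none
Why: Acid-promoted dehydrative thioetherification (SN1 through the 1-arylethyl cation, the reaction type used for benzhydrylsulfanylacetic acids), in which the soft thiol outcompetes the carboxyl group as nucleophile.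

Step 3
Reactants: 4 {[1-(2-bromo-5-methylphenyl)ethyl]sulfanyl}acetic acid
Product: 6 8-bromo-1,5-dimethylisothiochroman-4-one (racemic), via acid chloride 5 (not isolated)
Conditions: (COCl)2, cat. DMF, CH2Cl2, 0 °C to rt; then AlCl3 (1.3 equiv), CH2Cl2, 0 °C
Reagents that add atoms: oxalyl chloride, O=C(Cl)C(=O)Cl (supplies the chlorine of 5; none of its atoms stays in 6)
Why: Intramolecular Friedel–Crafts acylation (the standard isothiochroman-4-one synthesis), which can close only at the C–H ortho to the methyl group and meta to bromine because the other ortho position carries bromine, and this fixes the 1,2,3,4-substitution pattern.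

Step 4
Reactants: 6 8-bromo-1,5-dimethylisothiochroman-4-one
Product: 7 8-bromo-3,3-dichloro-1,5-dimethylisothiochroman-4-one (racemic, used crude)
Conditions: SO2Cl2 (2.1 equiv), CH2Cl2, 0 °C to rt; evaporation under exclusion of moisture
Reagents that add atoms: sulfuryl chloride, O=S(=O)(Cl)Cl
Why: Pummerer-type α-chlorination of a β-keto sulfide through the chlorosulfonium salt, in which both chlorinations go to C3 because its hydrogens, flanked by S and C=O, are far more acidic than the benzylic C1–H.

Step 5
Reactants: 7 8-bromo-3,3-dichloro-1,5-dimethylisothiochroman-4-one; 8 guaiazulene (1,4-dimethyl-7-(propan-2-yl)azulene)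
Product: 13 4-bromo-2-[3,8-dimethyl-5-(propan-2-yl)azulen-1-yl]-3,7-dimethyl-1H-inden-1-one, via chlorosulfide 9 (not isolated), via thionium chloride 10 (not isolated), via thiopyrylium olate 11 (not isolated), via thiirane 12 (not isolated)
Conditions: ZnCl2 (0.5 equiv, solution in Et2O), 2,6-di-tert-butyl-4-methylpyridine (1.1 equiv), PhCl, −20 °C, slow addition of 8 (1.0 equiv), then rt; then i-Pr2NEt (2.5 equiv), PPh3 (1.5 equiv), 100 °C
Reagents that add atoms: none
Why: Proposed new method: ZnCl2 ionises one C–Cl bond of 7 to an α-chloro-α-acyl thionium ion, which is attacked by C3 of guaiazulene, the only unsubstituted position of its nucleophilic five-membered ring (Friedel–Crafts alkylation with an α-chloro sulfide, buffered by the hindered pyridine), to give 9; sulfur and the azulenyl donor then expel the second chloride (10), and i-Pr2NEt removes the benzylic C1–H (isothiochroman numbering) next to the cationic sulfur to give the mesoionic 2-benzothiopyrylium-4-olate 11. The two ylide termini of 11 bond to each other (enolate carbon C3 onto thiocarbenium carbon C1, a strongly polarised four-electron closure that the six-membered ring forces to be disrotatory and cis), so the thiirane 12 and the five-membered carbocycle close in the same event, and PPh3 then takes the sulfur from 12 irreversibly, which contracts the six-membered ring by one atom and leaves the tetrasubstituted C2=C3 enone bond of the indenone. Each elementary step has a close relative (arylation of α-chloro sulfides, the olefin synthesis from α-chloro sulfides with base and PPh3, the thiirane/phosphine half of the Barton–Kellogg olefination and of the Eschenmoser sulfide contraction, formation of 2-benzothiopyrylium-4-olates by Pummerer dehydration, and the valence tautomerism of 2-benzopyrylium-4-olates with indenone oxides), and what is new is their union in one flask, on a gem-dichloride and with an azulene as the arene. The stereocentres of 9, 10 and 12 are transient (12 can only be cis-fused) and are all erased in 13, so no stereocontrol is needed. The step needs mono-arylation and C–C bond formation rather than chlorine transfer to the azulene: slow addition of 8 keeps the electrophile in excess, and cation 10 is too stabilised and too crowded by the peri methyl group of the azulene to accept a second azulene. It also needs ylide formation only after arylation, which the order of addition secures because the hindered pyridine is too weak a base to deprotonate the first thionium ion.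

Step 6
Reactants: 13 4-bromo-2-[3,8-dimethyl-5-(propan-2-yl)azulen-1-yl]-3,7-dimethyl-1H-inden-1-one
Product: 14 2-[3,8-dimethyl-5-(propan-2-yl)azulen-1-yl]-3,7-dimethyl-1-oxo-1H-indene-4-carbaldehyde (target)
Conditions: Pd(OAc)2 (2 mol %), di(1-adamantyl)-n-butylphosphine (6 mol %), TMEDA (1 equiv), CO/H2 (1:1, 5 bar), toluene, 100 °C
Reagents that add atoms: carbon monoxide, [C-]#[O+]
Why: Palladium-catalysed reductive carbonylation of an aryl bromide (oxidative addition to zerovalent palladium, CO insertion, hydrogenolysis of the acyl complex), under conditions that should leave the ketone, the tetrasubstituted enone and the azulene untouched.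

**Compound list**
1 | 2-bromo-5-methylbenzaldehyde | Cc1ccc(Br)c(C=O)c1 | starting material
2 | 1-(2-bromo-5-methylphenyl)ethan-1-ol (racemic) | CC(O)c1cc(C)ccc1Br | intermediate
3 | sulfanylacetic acid | OC(=O)CS | starting material
4 | {[1-(2-bromo-5-methylphenyl)ethyl]sulfanyl}acetic acid (racemic) | CC(SCC(=O)O)c1cc(C)ccc1Br | intermediate
5 | {[1-(2-bromo-5-methylphenyl)ethyl]sulfanyl}acetyl chloride (not isolated) | CC(SCC(=O)Cl)c1cc(C)ccc1Br | intermediate
6 | 8-bromo-1,5-dimethylisothiochroman-4-one (racemic) | CC1SCC(=O)c2c(C)ccc(Br)c21 | intermediate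
7 | 8-bromo-3,3-dichloro-1,5-dimethylisothiochroman-4-one (racemic) | CC1SC(Cl)(Cl)C(=O)c2c(C)ccc(Br)c21 | intermediate
8 | guaiazulene, 1,4-dimethyl-7-(propan-2-yl)azulene | Cc1ccc2c(C)ccc(C(C)C)cc1-2 | starting material
9 | 8-bromo-3-chloro-3-[3,8-dimethyl-5-(propan-2-yl)azulen-1-yl]-1,5-dimethylisothiochroman-4-one (diastereomer mixture, not isolated) | CC1SC(Cl)(c2cc(C)c3cc(C(C)C)ccc(C)c2-3)C(=O)c2c(C)ccc(Br)c21 | intermediate
10 | 8-bromo-3-[3,8-dimethyl-5-(propan-2-yl)azulen-1-yl]-1,5-dimethyl-4-oxo-1H-isothiochromen-2-ium chloride (charge shared with the azulene, not isolated) | CC1[S+]=C(c2cc(C)c3cc(C(C)C)ccc(C)c2-3)C(=O)c2c(C)ccc(Br)c21.[Cl-] | intermediate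
11 | 8-bromo-3-[3,8-dimethyl-5-(propan-2-yl)azulen-1-yl]-1,5-dimethyl-2-benzothiopyrylium-4-olate (mesoionic thiocarbonyl ylide, not isolated) | CC1=[S+]C(c2cc(C)c3cc(C(C)C)ccc(C)c2-3)=C([O-])c2c(C)ccc(Br)c21 | intermediate
12 | 4-bromo-2-[3,8-dimethyl-5-(propan-2-yl)azulen-1-yl]-3,7-dimethyl-2,3-epithio-2,3-dihydro-1H-inden-1-one (cis-fused, racemic, not isolated) | CC12SC1(c1cc(C)c3cc(C(C)C)ccc(C)c1-3)C(=O)c1c(C)ccc(Br)c12 | intermediate
13 | 4-bromo-2-[3,8-dimethyl-5-(propan-2-yl)azulen-1-yl]-3,7-dimethyl-1H-inden-1-one | CC1=C(c2cc(C)c3cc(C(C)C)ccc(C)c2-3)C(=O)c2c(C)ccc(Br)c21 | intermediate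
14 | 2-[3,8-dimethyl-5-(propan-2-yl)azulen-1-yl]-3,7-dimethyl-1-oxo-1H-indene-4-carbaldehyde | CC1=C(c2cc(C)c3cc(C(C)C)ccc(C)c2-3)C(=O)c2c(C)ccc(C=O)c21 | target

Total step count: 6. Longest linear sequence: 6 (1 to 14).

**Steps most likely to fail**

**Risk 1, step 5 (the labelled step).**
- Chlorine transfer from the gem-dichloride to the azulene may compete with C–C bond formation.
- The mesoionic ring may dimerise, or may rest as its proton-shifted vinyl sulfide, faster than it closes to the thiirane.
- The closure itself may be too slow at 100 °C.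

The fallback uses known chemistry. It sets out from 6 and comes back at 13.
- Oxidation of 6 with mCPBA (2.2 equiv) should give 8-bromo-1,5-dimethylisothiochroman-4-one 2,2-dioxide F1.
- Regitz diazo transfer (4-acetamidobenzenesulfonyl azide, Et3N) should give 8-bromo-3-diazo-1,5-dimethylisothiochroman-4-one 2,2-dioxide F2.
- Rh2(OAc)4-catalysed carbenoid C–H alkylation of 8 at its C3 should give 8-bromo-3-[3,8-dimethyl-5-(propan-2-yl)azulen-1-yl]-1,5-dimethylisothiochroman-4-one 2,2-dioxide F3.
- The sodium enolate of F3 (NaH) is chlorinated with C2Cl6 to 8-bromo-3-chloro-3-[3,8-dimethyl-5-(propan-2-yl)azulen-1-yl]-1,5-dimethylisothiochroman-4-one 2,2-dioxide F4.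
- KOt-Bu in THF then triggers a classical Ramberg–Bäcklund ring contraction through the episulfone to 13.

**Risk 2, step 4.**
- The second chlorination may stall.
- Chlorination may stray to the benzylic C1–H.
- The gem-dichloride may hydrolyse during handling.

The fallback reaches the same electrophile by Pummerer activation instead of halide abstraction. It sets out from 6 and comes back at 9, in the flask of step 5, and from there goes on to 13.
- N-chlorosuccinimide (1 equiv) should give 8-bromo-3-chloro-1,5-dimethylisothiochroman-4-one F5.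
- mCPBA (1 equiv, −78 °C) should give 8-bromo-3-chloro-1,5-dimethylisothiochroman-4-one 2-oxide F6.
- (CF3CO)2O with the hindered pyridine generates the α-chloro thionium ion in the presence of 8.
- The base/PPh3 stage then follows unchanged.

**Risk 3, step 6.**
- Oxidative addition at the C–Br bond, crowded by the neighbouring methyl-bearing C3, may be slow.
- Hydrodebromination may take over.

The fallback replaces carbonylation by cross-coupling and oxidation. It sets out from 13 and comes back at 14.
- Migita–Kosugi–Stille coupling with (tributylstannyl)methanol (Pd(PPh3)4, dioxane, 100 °C) should give 2-[3,8-dimethyl-5-(propan-2-yl)azulen-1-yl]-4-(hydroxymethyl)-3,7-dimethyl-1H-inden-1-one F7.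
- MnO2 in CH2Cl2 then oxidises the benzylic alcohol to 14.

**Further compounds**
F1 | step 5 | 8-bromo-1,5-dimethylisothiochroman-4-one 2,2-dioxide | CC1S(=O)(=O)CC(=O)c2c(C)ccc(Br)c21
F2 | step 5 | 8-bromo-3-diazo-1,5-dimethylisothiochroman-4-one 2,2-dioxide | CC1S(=O)(=O)C(=[N+]=[N-])C(=O)c2c(C)ccc(Br)c21
F3 | step 5 | 8-bromo-3-[3,8-dimethyl-5-(propan-2-yl)azulen-1-yl]-1,5-dimethylisothiochroman-4-one 2,2-dioxide | CC1S(=O)(=O)C(c2cc(C)c3cc(C(C)C)ccc(C)c2-3)C(=O)c2c(C)ccc(Br)c21
F4 | step 5 | 8-bromo-3-chloro-3-[3,8-dimethyl-5-(propan-2-yl)azulen-1-yl]-1,5-dimethylisothiochroman-4-one 2,2-dioxide | CC1S(=O)(=O)C(Cl)(c2cc(C)c3cc(C(C)C)ccc(C)c2-3)C(=O)c2c(C)ccc(Br)c21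
F5 | step 4 | 8-bromo-3-chloro-1,5-dimethylisothiochroman-4-one | CC1SC(Cl)C(=O)c2c(C)ccc(Br)c21
F6 | step 4 | 8-bromo-3-chloro-1,5-dimethylisothiochroman-4-one 2-oxide | CC1S(=O)C(Cl)C(=O)c2c(C)ccc(Br)c21
F7 | step 6 | 2-[3,8-dimethyl-5-(propan-2-yl)azulen-1-yl]-4-(hydroxymethyl)-3,7-dimethyl-1H-inden-1-one | CC1=C(c2cc(C)c3cc(C(C)C)ccc(C)c2-3)C(=O)c2c(C)ccc(CO)c21
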